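(The readings are simulated on assumed constants.)

| setting | dusk | winter | spring | Thursday's | Monday's | Wednesday's | Sunday's |
|---|---|---|---|---|---|---|---|
| substrate | 20 mM | 20 mM | 20 mM | 20 mM | 20 mM (fed, over 7.50 min) | 20 mM | 20 mM |
| reagent | 40 mM | 40 mM | 40 mM | 40.0 mM | 40.0 mM | 40.0 mM | 40.0 mM (fed, over 7.50 min) |
| initiator | 1 mM | 0.50 mM | 0.75 mM | 1.0 mM | 1.0 mM | 1.0 mM | 1.0 mM |
| remark | run made earlier | run made earlier | run made earlier | everything together in a closed stirred flask, run for 15 min | all but substrate at the start; substrate goes in evenly over 7.50 min, the run ends at 15 min | a single well-mixed tank run continuously and read at steady state, 15 min in it on average | a stirred flask in which reagent is dosed at a steady rate over 7.50 min without added volume, worked up at 15 min |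
| time |  |  |  | 15 min | 15 min |  | 15 min |

| run | time / min | target / % |
|---|---|---|
| dusk | 0.667 | 14.5 |
| dusk | 1.33 | 25.3 |
| dusk | 2.00 | 35.1 |
| dusk | 3.00 | 44.3 |
| dusk | 5.00 | 57.2 |
| dusk | 10.0 | 62.1 |
| winter | 0.667 | 9.3 |
| winter | 2.00 | 25.0 |
| winter | 3.00 | 34.0 |
| winter | 5.00 | 42.4 |
| winter | 6.00 | 46.3 |
| winter | 10.0 | 57.3 |
| spring | 0.667 | 12.2 |
| spring | 2.00 | 29.4 |
| spring | 3.00 | 36.9 |
| spring | 5.00 | 53.0 |
| spring | 6.00 | 55.1 |
| spring | 10.0 | 60.4 |

(standard deviation of a reading: 1 percentage point)

- a species is counted by the substrate in it: one ended chains B counts as two
- the stated concentrations are those of everything mixed, before any reaction; amounts are the same in each set-up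
- candidate steps: substrate <-> dormant form; 2 initiating radical -> ended chains A; initiator -> 2 initiating radical; target <-> isomer of the product; substrate + initiating radical -> chain carrier; reagent + target -> over-reaction product; reagent + chain carrier -> target + initiating radical; 2 chain carrier -> ended chains B
- the feed brings no volume worth counting
- the earlier runs were made in a closed, stirred flask

- the set-up with the highest amount of target at the outlet or at the end, in percent of the substrate put in ("none" if the first two lie within 2 percentage points) (Thursday's / Monday's / Wednesday's / Sunday's / none)
- amount of target at the outlet or at the end, in percent of the substrate put in, Thursday's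
- amount of target at the outlet or at the end, in percent of the substrate put in, Monday's
- amount of target at the outlet or at the end, in percent of the substrate put in, Wednesday's
- amount of target at the outlet or at the end, in percent of the substrate put in, Sunday's

**Small charge.** Start from the smaller charge: substrate at 20 mM stands against reagent at 40.0 mM, so substrate is the limiting reagent, and its balance is the one to write. Read the first dusk value, 14.5 % of target at 0.667 min, as substrate consumed; as a first-order constant it gives 0.235 min⁻¹. Multiply by the time: the consumption number 3.52 counts the substrate lifetimes held in the run.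

**Reading it.** Take the closed flask of Thursday's: the number gives 97.0 % of the substrate consumed. Take Wednesday's tank: feed equals outflow plus consumption, which gives 77.9 % consumed.

**Testing it.** The same constant reckons 90.5 % consumed in the dusk run at 10.0 min, but the reading there is 62.1 % of target, a read ratio of 0.687. So one number is not enough: it counts substrate consumed, not target standing. Assume that this dusk ratio carries over to other times and vessels, and reckon 66.7 % for Thursday's and 53.5 % for Wednesday's.

**The forecast.** It gives 58 %, 62 %, 49 % and 65.5 % for Thursday's, Monday's, Wednesday's and Sunday's, and names Sunday's: “Dosing reagent looks best, though narrowly.” Its Thursday's and Wednesday's values lie below the reckoning above.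

**The result.** In the same order the flasks give 60.2 %, 61.4 %, 62.1 % and 60.1 %. The verdict is none, since Wednesday's and Monday's, the two highest, differ by 0.70 percentage points, within 2 points.

    substrate ⇌ dormant form (K = 0.260, k = 0.00190 s⁻¹)
    2 initiating radical → ended chains A (k = 2.60 × 10⁶ M⁻¹ s⁻¹)
    initiator → 2 initiating radical (k = 0.00290 s⁻¹)
    target ⇌ isomer of the product (K = 0.440, k = 0.00350 s⁻¹)
    substrate + initiating radical → chain carrier (k = 1.90 × 10⁶ M⁻¹ s⁻¹)
    reagent + target → over-reaction product (k = 0.00580 M⁻¹ s⁻¹)
    reagent + chain carrier → target + initiating radical (k = 37000 M⁻¹ s⁻¹)
    2 chain carrier → ended chains B (k = 1.00 × 10⁹ M⁻¹ s⁻¹)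

**Target's clock.** Put target through the same number: forward isomerisation, half-life 3.3 min, gives 3.15 beside the 3.52 of substrate, while over-reaction at Thursday's charges, half-life 50 min, gives 0.209. That forward half-life is shorter than the over-reaction's and shorter than the run, and Sunday's, where the plain first-order fit reading all reacted substrate as target gives 85.4 %, stands at 60.1 %.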